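**Plan**

1. Numbering follows benzofuran (O1, C2, C3, C3a, C4 to C7, C7a); ring A is the benzo ring, ring B the dihydrofuran ring, ring C the aryl group on C2.
2. Retrosynthesis: the feruloyl ester is cut first at O–CH2 (carboxylate plus primary chloride), then ring B is cut at O1–C7a and C2–C3 together. This leaves an aryl diazoacetate (ring A, C3, triflate on C7a) and the silyl ether of O-pivaloyl vanillyl alcohol (ring C, C2, O1).
3. Feature used: C2 is benzylic to ring C and bears O1, so the C–H bond of ArCH2–OSi is the preferred site for insertion of a donor/acceptor carbene centred on C3 (benzylic to ring A, ester as masked CH2OH). C7a is ortho to C3a, so the freed O1 lies five atoms from the aryl triflate and closes ring B.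
4. Forward order: ring A is bought complete (dihydroconiferyl alcohol) and armed by iodination, triflation, chlorination and diazoacetate coupling. Ring B is then made in one flask (C2–C3 by carbene insertion, O1–C7a by palladium etherification); reduction and alkylation of ferulic acid join the chain ester last.
5. Stereochemistry: C2 and C3 both come from the chiral dirhodium catalyst in the insertion (syn ester, which is the trans-2,3 ring); the E alkene is brought in with ferulic acid.

Key step: step 7

Assumption: Rh2(PTAD)4, dirhodium tetrakis[(1-adamantyl)(phthalimido)acetate], is taken as whichever enantiomer delivers the (2R,3R)-syn insertion product 10.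

**Step 1**
Reactants: 1 4-(3-hydroxypropyl)-2-methoxyphenol (dihydroconiferyl alcohol)
Product: 2 4-(3-hydroxypropyl)-2-iodo-6-methoxyphenol
Conditions: I2, NaHCO3, THF–H2O, 0 → 25 °C
Reagents that add atoms: iodine, [I][I]
Why: Electrophilic aromatic iodination of the phenolate, whose para position is blocked by the side chain and whose only free ortho position is the future C3a, should place iodine there; no stereocentre is formed.

**Step 2**
Reactants: 2 4-(3-hydroxypropyl)-2-iodo-6-methoxyphenol
Product: 3 4-(3-hydroxypropyl)-2-iodo-6-methoxyphenyl trifluoromethanesulfonate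
Conditions: PhNTf2, Et3N, DMAP (cat.), CH2Cl2, 25 °C
Reagents that add atoms: N-phenylbis(trifluoromethanesulfonimide), O=S(=O)(N(c1ccccc1)S(=O)(=O)C(F)(F)F)C(F)(F)F
Why: Phenol triflation with the mild triflyl donor PhNTf2 should sulfonylate the phenolate but not the primary alcohol, and it turns the oxygen on C7a into the leaving group that O1 displaces later.

**Step 3**
Reactants: 3 4-(3-hydroxypropyl)-2-iodo-6-methoxyphenyl trifluoromethanesulfonate
Product: 4 4-(3-chloropropyl)-2-iodo-6-methoxyphenyl trifluoromethanesulfonate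
Conditions: PPh3, NCS, THF, 0 → 25 °C
Reagents that add atoms: N-chlorosuccinimide, O=C1CCC(=O)N1Cl
Why: In this Appel reaction the alkoxyphosphonium ion of the primary alcohol is displaced by chloride in an SN2 step while aryl iodide and aryl triflate are inert, and the chloride marks the place of the later ester C–O bond.

**Step 4**
Reactants: 4 4-(3-chloropropyl)-2-iodo-6-methoxyphenyl trifluoromethanesulfonate; 5 ethyl diazoacetate
Product: 6 ethyl 2-[5-(3-chloropropyl)-3-methoxy-2-{[(trifluoromethyl)sulfonyl]oxy}phenyl]-2-diazoacetate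
Conditions: Pd(PPh3)4 (5 mol%), Ag2CO3 (0.5 equiv), Et3N, toluene, 25 °C
Reagents that add atoms: none
Why: Palladium-catalysed cross-coupling of an aryl iodide with the C–H bond of a diazoacetate keeps the diazo group, and zerovalent palladium should insert into the C–I bond far faster than into the C–OTf bond at room temperature.

**Step 5**
Reactants: 7 4-(hydroxymethyl)-2-methoxyphenol (vanillyl alcohol)
Product: 8 4-(hydroxymethyl)-2-methoxyphenyl 2,2-dimethylpropanoate
Conditions: PivCl, K2CO3, acetone, 0 → 25 °C
Reagents that add atoms: pivaloyl chloride, CC(C)(C)C(=O)Cl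
Why: Chemoselective O-acylation of the phenolate should occur because carbonate does not ionise the benzylic alcohol, which reacts only slowly with the hindered acid chloride in the absence of an acylation catalyst.

**Step 6**
Reactants: 8 4-(hydroxymethyl)-2-methoxyphenyl 2,2-dimethylpropanoate
Product: 9 4-({[tert-butyl(dimethyl)silyl]oxy}methyl)-2-methoxyphenyl 2,2-dimethylpropanoate
Conditions: TBSCl, imidazole, DMF, 25 °C
Reagents that add atoms: tert-butyl(chloro)dimethylsilane, CC(C)(C)[Si](C)(C)Cl
Why: Imidazole-promoted silylation of the primary alcohol gives the benzyl silyl ether whose CH2 group is the insertion site of the key step.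

**Step 7**
Reactants: 6 ethyl 2-[5-(3-chloropropyl)-3-methoxy-2-{[(trifluoromethyl)sulfonyl]oxy}phenyl]-2-diazoacetate; 9 4-({[tert-butyl(dimethyl)silyl]oxy}methyl)-2-methoxyphenyl 2,2-dimethylpropanoate
Product: 12 ethyl (2R,3R)-5-(3-chloropropyl)-2-[4-(2,2-dimethylpropanoyloxy)-3-methoxyphenyl]-7-methoxy-2,3-dihydro-1-benzofuran-3-carboxylate, via syn silyloxy ester 10 (not isolated), via syn hydroxy ester 11 (not isolated)
Conditions: Rh2(PTAD)4 (1 mol%, one enantiomer, chosen to give (2R,3R)-10), PhCF3, 25 °C, slow addition of 6 to 9 (1.5 equiv); then Bu4NF, AcOH, THF, 0 → 25 °C; then Pd(OAc)2 (5 mol%), 2-(di-tert-butylphosphino)-1,1'-binaphthyl, K3PO4, 60 °C (one flask)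
Reagents that add atoms: none
Why: Loss of dinitrogen from 6 at the chiral dirhodium tetracarboxylate gives a donor/acceptor carbene at C3 that inserts, through a concerted hydride-transfer-like three-centre transition state, into the benzylic C–H bond of 9 and so forms the C3–C2 bond; fluoride then frees the oxygen on C2, zerovalent palladium inserts into the C7a–OTf bond, the alkoxide binds, and C–O reductive elimination from the six-membered aryl(alkoxo)palladium ring forms the O1–C7a bond. The closest known reaction types are the enantioselective insertion of aryldiazoacetate carbenes into the C–H bond next to oxygen of benzyl silyl ethers, a catalytic surrogate of the aldol reaction, and the palladium-catalysed intramolecular etherification of 2-(2-halophenyl)ethanols. Ring B closes at C7a by attack of O1 (formally 5-exo at an aromatic carbon, in fact a reductive elimination that contracts a six-membered palladacycle), and ring A is present from the start. C2 and C3 are both set in the insertion by the chiral carboxylate ligands of the catalyst, which select the carbene face and one of the two enantiotopic benzylic hydrogens and should give the syn isomer, and neither centre is touched afterwards, so the syn ester becomes the trans-2,3 ring. The step needs site selectivity for the ArCH2–O group of 9 over the methoxy, tert-butyl, silyl-methyl and chloropropyl C–H bonds and over attack on the arenes, which is secured because that CH2 group alone is both benzylic and attached to a silyloxy group, while the pivalate lowers the electron density of ring C and the triflate that of ring A. It also needs the freed alkoxide to cyclise before retro-aldol cleavage or epimerisation at C3, which the acetic acid buffer, the weak phosphate base and the intramolecular capture on palladium are meant to ensure, and the triflate is the only site for oxidative addition because the primary alkyl chloride is inert.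

**Step 8**
Reactants: 12 ethyl (2R,3R)-5-(3-chloropropyl)-2-[4-(2,2-dimethylpropanoyloxy)-3-methoxyphenyl]-7-methoxy-2,3-dihydro-1-benzofuran-3-carboxylate
Product: 13 [(2R,3S)-5-(3-chloropropyl)-2-(4-hydroxy-3-methoxyphenyl)-7-methoxy-2,3-dihydro-1-benzofuran-3-yl]methanol
Conditions: iBu2AlH (excess), CH2Cl2, −78 → 0 °C; aqueous Rochelle salt work-up
Reagents that add atoms: none
Why: Hydride reduction turns the ester into the primary alcohol and cleaves the aryl pivalate in the same operation, the alkyl chloride and both stereocentres are left alone, and the descriptor at C3 changes from R to S only because the substituent priorities change.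

**Step 9**
Reactants: 13 [(2R,3S)-5-(3-chloropropyl)-2-(4-hydroxy-3-methoxyphenyl)-7-methoxy-2,3-dihydro-1-benzofuran-3-yl]methanol; 14 (2E)-3-(4-hydroxy-3-methoxyphenyl)prop-2-enoic acid (ferulic acid)
Product: 15 3-[(2R,3S)-2-(4-hydroxy-3-methoxyphenyl)-3-(hydroxymethyl)-7-methoxy-2,3-dihydro-1-benzofuran-5-yl]propyl (2E)-3-(4-hydroxy-3-methoxyphenyl)prop-2-enoate
Conditions: KHCO3, NaI (cat.), DMF, 60 °C
Reagents that add atoms: none
Why: Carboxylate O-alkylation (SN2 with iodide catalysis of the Finkelstein type) should be chemoselective because hydrogencarbonate ionises only the carboxylic acid and leaves the two phenols and the primary alcohol protonated, and the E alkene and both stereocentres are not affected.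

**Compound list**

1 | 4-(3-hydroxypropyl)-2-methoxyphenol (dihydroconiferyl alcohol) | COc1cc(CCCO)ccc1O | starting material
2 | 4-(3-hydroxypropyl)-2-iodo-6-methoxyphenol | COc1cc(CCCO)cc(I)c1O | intermediate
3 | 4-(3-hydroxypropyl)-2-iodo-6-methoxyphenyl trifluoromethanesulfonate | COc1cc(CCCO)cc(I)c1OS(=O)(=O)C(F)(F)F | intermediate
4 | 4-(3-chloropropyl)-2-iodo-6-methoxyphenyl trifluoromethanesulfonate | COc1cc(CCCCl)cc(I)c1OS(=O)(=O)C(F)(F)F | intermediate
5 | ethyl diazoacetate | CCOC(=O)C=[N+]=[N-] | starting material
6 | ethyl 2-[5-(3-chloropropyl)-3-methoxy-2-{[(trifluoromethyl)sulfonyl]oxy}phenyl]-2-diazoacetate | CCOC(=O)C(=[N+]=[N-])c1cc(CCCCl)cc(OC)c1OS(=O)(=O)C(F)(F)F | intermediate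
7 | 4-(hydroxymethyl)-2-methoxyphenol (vanillyl alcohol) | COc1cc(CO)ccc1O | starting material
8 | 4-(hydroxymethyl)-2-methoxyphenyl 2,2-dimethylpropanoate | COc1cc(CO)ccc1OC(=O)C(C)(C)C | intermediate
9 | 4-({[tert-butyl(dimethyl)silyl]oxy}methyl)-2-methoxyphenyl 2,2-dimethylpropanoate | COc1cc(CO[Si](C)(C)C(C)(C)C)ccc1OC(=O)C(C)(C)C | intermediate
10 | ethyl (2R,3R)-3-{[tert-butyl(dimethyl)silyl]oxy}-2-[5-(3-chloropropyl)-3-methoxy-2-{[(trifluoromethyl)sulfonyl]oxy}phenyl]-3-[4-(2,2-dimethylpropanoyloxy)-3-methoxyphenyl]propanoate | ClCCCc1cc(OC)c(OS(=O)(=O)C(F)(F)F)c(c1)[C@@H](C(=O)OCC)[C@H](c1ccc(OC(=O)C(C)(C)C)c(OC)c1)O[Si](C)(C)C(C)(C)C | intermediate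
11 | ethyl (2R,3R)-2-[5-(3-chloropropyl)-3-methoxy-2-{[(trifluoromethyl)sulfonyl]oxy}phenyl]-3-[4-(2,2-dimethylpropanoyloxy)-3-methoxyphenyl]-3-hydroxypropanoate | ClCCCc1cc(OC)c(OS(=O)(=O)C(F)(F)F)c(c1)[C@@H](C(=O)OCC)[C@H](c1ccc(OC(=O)C(C)(C)C)c(OC)c1)O | intermediate
12 | ethyl (2R,3R)-5-(3-chloropropyl)-2-[4-(2,2-dimethylpropanoyloxy)-3-methoxyphenyl]-7-methoxy-2,3-dihydro-1-benzofuran-3-carboxylate | ClCCCc1cc(OC)c2c(c1)[C@@H](C(=O)OCC)[C@H](c1ccc(OC(=O)C(C)(C)C)c(OC)c1)O2 | intermediate
13 | [(2R,3S)-5-(3-chloropropyl)-2-(4-hydroxy-3-methoxyphenyl)-7-methoxy-2,3-dihydro-1-benzofuran-3-yl]methanol | ClCCCc1cc(OC)c2c(c1)[C@@H](CO)[C@H](c1ccc(O)c(OC)c1)O2 | intermediate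
14 | (2E)-3-(4-hydroxy-3-methoxyphenyl)prop-2-enoic acid (ferulic acid) | COc1cc(/C=C/C(=O)O)ccc1O | starting material
15 | 3-[(2R,3S)-2-(4-hydroxy-3-methoxyphenyl)-3-(hydroxymethyl)-7-methoxy-2,3-dihydro-1-benzofuran-5-yl]propyl (2E)-3-(4-hydroxy-3-methoxyphenyl)prop-2-enoate | COc1cc(/C=C/C(=O)OCCCc2cc(OC)c3c(c2)[C@@H](CO)[C@H](c2ccc(O)c(OC)c2)O3)ccc1O | target

**Totals and risks**

Total step count: 9
Longest linear sequence: 7 steps (steps 1, 2, 3, 4, 7, 8, 9)

Steps most likely to fail:

Step 7. The ortho-triflyloxy aryl carbene may insert with poor facial or site selectivity, or it may attack ring C. In the later stages the triflyl group may migrate to the freed alkoxide, or retro-aldol cleavage may occur before the C–O bond forms. The fallback sets out from 4 and comes back at 13; it makes the C2–C3 bond by an auxiliary-controlled aldol reaction and the O1–C7a bond in a separate etherification. Iodide 4 is coupled with the Reformatsky reagent BrZnCH2CO2tBu (Pd(PPh3)4, THF) to the tert-butyl arylacetate F1, and CF3CO2H cleaves this to the arylacetic acid F2. Coupling of F2 with (R)-4-benzyl-1,3-oxazolidin-2-one (DCC, DMAP) gives the imide F3. Alcohol 8 is oxidised with MnO2 to the aldehyde F4. The dibutylboron enolate of F3 (Bu2BOTf, iPr2NEt, CH2Cl2, −78 °C) adds to F4 in an Evans aldol reaction and should give the syn aldol F5 with the (2R,3R) configuration. Palladium-catalysed etherification (Pd(OAc)2, 2-(di-tert-butylphosphino)-1,1'-binaphthyl, K3PO4, toluene) closes ring B to the cyclised imide F6. LiBH4 in THF–MeOH then removes the auxiliary reductively and cleaves the pivalate, which gives 13.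

Step 4. Oxidative addition at the hindered iodide may be slow, or palladium may decompose the diazo ester before the coupling is complete. The fallback sets out from 4 and comes back at 6. Iodide 4 is coupled with the Reformatsky reagent BrZnCH2CO2Et (Pd(PPh3)4, THF) to the ethyl arylacetate F7. Regitz diazo transfer (4-acetamidobenzenesulfonyl azide, DBU, MeCN) then converts F7 into 6.

Step 9. O-alkylation of a phenol may compete with the carboxylate, or substitution at the primary chloride may be too slow at a temperature the product tolerates. The fallback sets out from 13 and comes back at 15; it takes the phenol of the acid out of the alkylation and builds the aryl–alkene bond last. Chloride 13 is displaced by an excess of potassium acrylate (acrylic acid, KHCO3, NaI, DMF) to the acrylate ester F8. A Heck reaction of F8 with commercial 4-iodo-2-methoxyphenol (Pd(OAc)2, NaHCO3, Bu4NCl, DMF, 80 °C) should then form the E-configured feruloyl alkene and give 15.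

**Further compounds**

F1 | step 7 | tert-butyl 2-[5-(3-chloropropyl)-3-methoxy-2-{[(trifluoromethyl)sulfonyl]oxy}phenyl]acetate | CC(C)(C)OC(=O)Cc1cc(CCCCl)cc(OC)c1OS(=O)(=O)C(F)(F)F
F2 | step 7 | 2-[5-(3-chloropropyl)-3-methoxy-2-{[(trifluoromethyl)sulfonyl]oxy}phenyl]acetic acid | OC(=O)Cc1cc(CCCCl)cc(OC)c1OS(=O)(=O)C(F)(F)F
F3 | step 7 | (4R)-4-benzyl-3-{[5-(3-chloropropyl)-3-methoxy-2-{[(trifluoromethyl)sulfonyl]oxy}phenyl]acetyl}-1,3-oxazolidin-2-one | O=C(Cc1cc(CCCCl)cc(OC)c1OS(=O)(=O)C(F)(F)F)N1[C@H](Cc2ccccc2)COC1=O
F4 | step 7 | 4-formyl-2-methoxyphenyl 2,2-dimethylpropanoate | COc1cc(C=O)ccc1OC(=O)C(C)(C)C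
F5 | step 7 | (4R)-4-benzyl-3-[(2R,3R)-2-[5-(3-chloropropyl)-3-methoxy-2-{[(trifluoromethyl)sulfonyl]oxy}phenyl]-3-[4-(2,2-dimethylpropanoyloxy)-3-methoxyphenyl]-3-hydroxypropanoyl]-1,3-oxazolidin-2-one | ClCCCc1cc(OC)c(OS(=O)(=O)C(F)(F)F)c(c1)[C@@H](C(=O)N1[C@H](Cc2ccccc2)COC1=O)[C@H](c1ccc(OC(=O)C(C)(C)C)c(OC)c1)O
F6 | step 7 | (4R)-4-benzyl-3-{[(2R,3R)-5-(3-chloropropyl)-2-[4-(2,2-dimethylpropanoyloxy)-3-methoxyphenyl]-7-methoxy-2,3-dihydro-1-benzofuran-3-yl]carbonyl}-1,3-oxazolidin-2-one | ClCCCc1cc(OC)c2c(c1)[C@@H](C(=O)N1[C@H](Cc3ccccc3)COC1=O)[C@H](c1ccc(OC(=O)C(C)(C)C)c(OC)c1)O2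
F7 | step 4 | ethyl 2-[5-(3-chloropropyl)-3-methoxy-2-{[(trifluoromethyl)sulfonyl]oxy}phenyl]acetate | CCOC(=O)Cc1cc(CCCCl)cc(OC)c1OS(=O)(=O)C(F)(F)F
F8 | step 9 | 3-[(2R,3S)-2-(4-hydroxy-3-methoxyphenyl)-3-(hydroxymethyl)-7-methoxy-2,3-dihydro-1-benzofuran-5-yl]propyl prop-2-enoate | C=CC(=O)OCCCc1cc(OC)c2c(c1)[C@@H](CO)[C@H](c1ccc(O)c(OC)c1)O2
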